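**Plan**

- Retrosynthesis (flavanone numbering O1, C2, C3, C4, C4a, C5–C8, C8a): the aryl ether bond O1–C8a of ring C and the C4a–C5 bond of ring A are cut together, so that ring A goes back to a 2-substituted 4H-pyran-4-one.
- Enabling feature: ring A is a 4-acylresorcinol. Its two oxygens (O1 on C8a, OH on C7) stand 1,3 like C-2 and the C-4 carbonyl of a 4-pyranone, and the C4 ketone makes the C4a methylene acidic enough to re-close the carbocycle by aldol condensation.
- Further cuts: C4–C4a (Weinreb amide plus the lateral anion of 2-methyl-4H-pyran-4-one), the ester carbon of a beta-keto ester (Claisen), and the geranyl–O bond.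
- Forward order: geranyl ether, beta-keto ester, (S)-carbinol, Weinreb amide, pyranonyl ketone; then one operation closes ring C, opens the pyranone and closes ring A as the arene with the 7-OH free.
- Stereochemistry: C2 is set by asymmetric transfer hydrogenation of the aryl ketone (step 3) and kept, because the C2–O bond is never broken.

Key step: step 6

Assumption: the descriptor in the SMILES corresponds to the (2S)-flavanone, and 2-methyl-4H-pyran-4-one is taken as commercially available. "Geranyl" means (2E)-3,7-dimethylocta-2,6-dien-1-yl.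

**Route**

Step 1
Reactants: 1 4'-hydroxyacetophenone; 2 geranyl bromide
Product: 3 1-[4-(geranyloxy)phenyl]ethan-1-one
Conditions: K2CO3, DMF, 23 °C
Reagents that add atoms: none
Why: Williamson ether synthesis, in which the phenoxide displaces bromide from the primary allylic carbon by SN2 and the (E)-alkene geometry is kept.

Step 2
Reactants: 3 1-[4-(geranyloxy)phenyl]ethan-1-one
Product: 4 ethyl 3-[4-(geranyloxy)phenyl]-3-oxopropanoate
Conditions: (EtO)2CO, NaH, THF, 65 °C; then AcOH
Reagents that add atoms: diethyl carbonate, CCOC(=O)OCC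
Why: Crossed Claisen condensation of the methyl ketone enolate with diethyl carbonate, driven by formation of the stabilised enolate of the beta-keto ester, under conditions to which the geranyl aryl ether is inert.

Step 3
Reactants: 4 ethyl 3-[4-(geranyloxy)phenyl]-3-oxopropanoate
Product: 5 ethyl (3S)-3-[4-(geranyloxy)phenyl]-3-hydroxypropanoate
Conditions: RuCl[(S,S)-TsDPEN](p-cymene) (1 mol %), HCO2H/Et3N (1:1), DMF, 40 °C
Reagents that add atoms: none
Why: Noyori asymmetric transfer hydrogenation, in which the ruthenium hydride of the (S,S)-TsDPEN complex reduces the aryl ketone through an outer-sphere six-membered transition state with the aryl group under the p-cymene ligand, which should give the (S)-carbinol while the ester and the trisubstituted alkenes are not reduced and the non-acidic medium spares the allylic ether.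

Step 4
Reactants: 5 ethyl (3S)-3-[4-(geranyloxy)phenyl]-3-hydroxypropanoate
Product: 6 (3S)-3-[4-(geranyloxy)phenyl]-3-hydroxy-N-methoxy-N-methylpropanamide
Conditions: MeNH(OMe)·HCl, i-PrMgCl, THF, −20 → 0 °C; aq NH4Cl
Reagents that add atoms: N,O-dimethylhydroxylamine hydrochloride, CNOC.Cl
Why: Weinreb amide synthesis by aminolysis of the ester with the magnesium amide of N,O-dimethylhydroxylamine, the carbinol being carried as its magnesium alkoxide, which at this temperature should neither eliminate nor cleave by retro-aldol reaction.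

Step 5
Reactants: 6 (3S)-3-[4-(geranyloxy)phenyl]-3-hydroxy-N-methoxy-N-methylpropanamide; 7 2-methyl-4H-pyran-4-one
Product: 9 2-{(4S)-4-[4-(geranyloxy)phenyl]-4-hydroxy-2-oxobutyl}-4H-pyran-4-one, via lithium 2-methylidene-2H-pyran-4-olate 8 (not isolated)
Conditions: 7 (3.3 equiv), LiN(SiMe3)2 (3.2 equiv), THF, −78 °C; then 6, −78 → −40 °C; AcOH, −78 °C, pH 6 buffer
Reagents that add atoms: none
Why: Weinreb ketone synthesis with a vinylogous enolate, in which LiN(SiMe3)2 removes a proton from the 2-methyl group of 7 (the gamma position of the vinylogous ester) and dienolate 8 adds through that carbon to the amide to give a chelated tetrahedral adduct that releases the ketone only on the acidic quench, one equivalent of 8 being spent on the free hydroxyl group.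

Step 6
Reactants: 9 2-{(4S)-4-[4-(geranyloxy)phenyl]-4-hydroxy-2-oxobutyl}-4H-pyran-4-one
Product: 12 (2S)-2-[4-(geranyloxy)phenyl]-7-hydroxy-2,3-dihydro-4H-chromen-4-one, via spiroketal enone 10 (not isolated), via formyl diketone 11 (not isolated)
Conditions: KOt-Bu (1.1 equiv), THF/t-BuOH (5:1), 0.02 M, −20 → 0 °C; then AcOH
Reagents that add atoms: none
Why: Proposed new method: the alkoxide of 9 should add in conjugate fashion to C-2 of the 4-pyranone (6-exo-trig, closing ring C through the O1–C8a bond) to give spiroketal 10, E1cB expulsion of the pyranone ring oxygen as a formyl-ketone enolate should then give the 2,3-dihydropyran-4-one 11, and its C-5 carbon (the future C4a, alpha to the C4 ketone) should attack the unmasked aldehyde (6-exo-trig aldol) and lose water to give ring A as the phenol. The closest known reaction types are the intramolecular conjugate addition of hydroxyl groups to 4-pyranones that gives spiroketal enones, the conversion of 2-methylpyrylium salts into phenols or N,N-dialkylanilines by hydroxide or secondary amines through ring opening and aldol-type re-closure, and the base-induced aldol aromatisation of pyranone-masked polyketones. No new stereocentre remains, since the spiro carbon of 10 is transient and C2 keeps its (S) configuration because its C–O bond is never broken. The step needs the carbinol oxygen, and neither the pyranone oxygen nor an external nucleophile, to end on C8a; the six-membered tether, the hindered base, the non-nucleophilic medium and high dilution should secure this, since an external nucleophile would attack the unsubstituted C-6 of the pyranone. It also needs the cyclisation to outrun retro-aldol cleavage and E1cB dehydration of the beta-hydroxy ketone; the acidic pyranonyl-CH2-CO methylene takes up the base as an enolate of the C4 ketone, which should protect C3, and the product is held as its 7-phenoxide, which disfavours ring opening to the chalcone.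

**Compound list**

1 | 4'-hydroxyacetophenone | CC(=O)c1ccc(O)cc1 | starting material
2 | geranyl bromide, (2E)-1-bromo-3,7-dimethylocta-2,6-diene | CC(C)=CCC/C(C)=C/CBr | starting material
3 | 1-[4-(geranyloxy)phenyl]ethan-1-one | CC(C)=CCC/C(C)=C/COc1ccc(C(C)=O)cc1 | intermediate
4 | ethyl 3-[4-(geranyloxy)phenyl]-3-oxopropanoate | CC(C)=CCC/C(C)=C/COc1ccc(C(=O)CC(=O)OCC)cc1 | intermediate
5 | ethyl (3S)-3-[4-(geranyloxy)phenyl]-3-hydroxypropanoate | CC(C)=CCC/C(C)=C/COc1ccc([C@@H](O)CC(=O)OCC)cc1 | intermediate
6 | (3S)-3-[4-(geranyloxy)phenyl]-3-hydroxy-N-methoxy-N-methylpropanamide | CC(C)=CCC/C(C)=C/COc1ccc([C@@H](O)CC(=O)N(C)OC)cc1 | intermediate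
7 | 2-methyl-4H-pyran-4-one | CC1=CC(=O)C=CO1 | starting material
8 | lithium 2-methylidene-2H-pyran-4-olate (formed in the flask, not isolated) | C=C1C=C(O[Li])C=CO1 | intermediate
9 | 2-{(4S)-4-[4-(geranyloxy)phenyl]-4-hydroxy-2-oxobutyl}-4H-pyran-4-one | CC(C)=CCC/C(C)=C/COc1ccc([C@@H](O)CC(=O)CC2=CC(=O)C=CO2)cc1 | intermediate
10 | (8S)-8-[4-(geranyloxy)phenyl]-1,7-dioxaspiro[5.5]undec-2-ene-4,10-dione, both spiro epimers (not isolated) | CC(C)=CCC/C(C)=C/COc1ccc([C@@H]2CC(=O)CC3(CC(=O)C=CO3)O2)cc1 | intermediate
11 | (2S)-6-(2,4-dioxobutyl)-2-[4-(geranyloxy)phenyl]-2,3-dihydro-4H-pyran-4-one, as its enolate (not isolated) | CC(C)=CCC/C(C)=C/COc1ccc([C@@H]2CC(=O)C=C(CC(=O)CC=O)O2)cc1 | intermediate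
12 | (2S)-2-[4-(geranyloxy)phenyl]-7-hydroxy-2,3-dihydro-4H-chromen-4-one | CC(C)=CCC/C(C)=C/COc1ccc([C@@H]2CC(=O)c3ccc(O)cc3O2)cc1 | target

**Step count**

Total steps: 6. Longest linear sequence: 6 steps (1 → 3 → 4 → 5 → 6 → 9 → 12).

**Steps most likely to fail**

1. Step 6 (proposed new method). The alkoxide may be lost to retro-aldol cleavage before it adds to the pyranone. Ring C may open to the chalcone by E1cB elimination under base and re-close without stereocontrol. A second molecule or an external nucleophile may open the pyranone at C-6, so that oligomers form or the wrong oxygen is kept on the arene. The fallback uses known chemistry, makes the aryl ether bond by intramolecular nucleophilic aromatic substitution, sets out from 6 and comes back at 12. Commercial 4-bromo-3-fluorophenol is silylated (i-Pr3SiCl, imidazole, DMF) to (4-bromo-3-fluorophenoxy)tri(propan-2-yl)silane F1. Bromine–lithium exchange (n-BuLi, THF, −78 °C) gives [2-fluoro-4-(triisopropylsilyloxy)phenyl]lithium F2 (not isolated). Added in excess (2.2 equiv) to 6 at −78 °C, this should give after work-up (3S)-1-[2-fluoro-4-(triisopropylsilyloxy)phenyl]-3-[4-(geranyloxy)phenyl]-3-hydroxypropan-1-one F3. KN(SiMe3)2 in THF at −40 → 0 °C should then close ring C by displacement of the fluoride ortho to the ketone, with retention at the carbinol carbon, to give (2S)-2-[4-(geranyloxy)phenyl]-7-(triisopropylsilyloxy)-2,3-dihydro-4H-chromen-4-one F4. Buffered fluoride (Bu4NF/AcOH, THF, 0 °C) frees the phenol to give 12.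

2. Step 5. Dienolate 8 may be consumed by conjugate addition to C-6 of unreacted 7, and its addition to the alkoxide-bearing amide may be too slow at a temperature where 8 is stable. The fallback replaces acylation by aldol addition and oxidation, sets out from 6 and comes back at 9. Compound 6 is silylated (t-BuMe2SiCl, imidazole, DMF) to (3S)-3-(tert-butyldimethylsilyloxy)-3-[4-(geranyloxy)phenyl]-N-methoxy-N-methylpropanamide F5. i-Bu2AlH (THF, −78 °C) reduces it to (3S)-3-(tert-butyldimethylsilyloxy)-3-[4-(geranyloxy)phenyl]propanal F6. The far more electrophilic aldehyde should capture 8 at −78 °C to give 2-{(4S)-4-(tert-butyldimethylsilyloxy)-4-[4-(geranyloxy)phenyl]-2-hydroxybutyl}-4H-pyran-4-one F7 as both carbinol epimers. Dess–Martin periodinane (CH2Cl2, NaHCO3, 0 °C) oxidises both epimers to 2-{(4S)-4-(tert-butyldimethylsilyloxy)-4-[4-(geranyloxy)phenyl]-2-oxobutyl}-4H-pyran-4-one F8. HF·pyridine (THF, 0 °C) removes the silyl group to give 9.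

3. Step 3. Hydride transfer to the electron-rich aryl ketone may be slow and facial discrimination incomplete, and the allylic ether may erode on long reaction times. The fallback replaces asymmetric catalysis by kinetic resolution, sets out from 4 and comes back at 5. Compound 4 is reduced without stereocontrol (NaBH4, EtOH, 0 °C) to racemic ethyl 3-[4-(geranyloxy)phenyl]-3-hydroxypropanoate F9. Lipase-catalysed transesterification with vinyl acetate (Burkholderia cepacia lipase, t-BuOMe, 30 °C) should acylate the (R)-enantiomer, as lipases generally do with aryl alkyl carbinols, giving ethyl (3R)-3-acetoxy-3-[4-(geranyloxy)phenyl]propanoate F10. The unreacted (S)-alcohol is separated by chromatography and re-enters the route as 5.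

**Further compounds**

F1 | step 6 | (4-bromo-3-fluorophenoxy)tri(propan-2-yl)silane | CC(C)[Si](Oc1ccc(Br)c(F)c1)(C(C)C)C(C)C
F2 | step 6 | [2-fluoro-4-(triisopropylsilyloxy)phenyl]lithium | [Li]c1ccc(O[Si](C(C)C)(C(C)C)C(C)C)cc1F
F3 | step 6 | (3S)-1-[2-fluoro-4-(triisopropylsilyloxy)phenyl]-3-[4-(geranyloxy)phenyl]-3-hydroxypropan-1-one | CC(C)=CCC/C(C)=C/COc1ccc([C@@H](O)CC(=O)c2ccc(O[Si](C(C)C)(C(C)C)C(C)C)cc2F)cc1
F4 | step 6 | (2S)-2-[4-(geranyloxy)phenyl]-7-(triisopropylsilyloxy)-2,3-dihydro-4H-chromen-4-one | CC(C)=CCC/C(C)=C/COc1ccc([C@@H]2CC(=O)c3ccc(O[Si](C(C)C)(C(C)C)C(C)C)cc3O2)cc1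
F5 | step 5 | (3S)-3-(tert-butyldimethylsilyloxy)-3-[4-(geranyloxy)phenyl]-N-methoxy-N-methylpropanamide | CC(C)=CCC/C(C)=C/COc1ccc([C@@H](O[Si](C)(C)C(C)(C)C)CC(=O)N(C)OC)cc1
F6 | step 5 | (3S)-3-(tert-butyldimethylsilyloxy)-3-[4-(geranyloxy)phenyl]propanal | CC(C)=CCC/C(C)=C/COc1ccc([C@@H](O[Si](C)(C)C(C)(C)C)CC=O)cc1
F7 | step 5 | 2-{(4S)-4-(tert-butyldimethylsilyloxy)-4-[4-(geranyloxy)phenyl]-2-hydroxybutyl}-4H-pyran-4-one, both carbinol epimers | CC(C)=CCC/C(C)=C/COc1ccc([C@@H](O[Si](C)(C)C(C)(C)C)CC(O)CC2=CC(=O)C=CO2)cc1
F8 | step 5 | 2-{(4S)-4-(tert-butyldimethylsilyloxy)-4-[4-(geranyloxy)phenyl]-2-oxobutyl}-4H-pyran-4-one | CC(C)=CCC/C(C)=C/COc1ccc([C@@H](O[Si](C)(C)C(C)(C)C)CC(=O)CC2=CC(=O)C=CO2)cc1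
F9 | step 3 | racemic ethyl 3-[4-(geranyloxy)phenyl]-3-hydroxypropanoate | CC(C)=CCC/C(C)=C/COc1ccc(C(O)CC(=O)OCC)cc1
F10 | step 3 | ethyl (3R)-3-acetoxy-3-[4-(geranyloxy)phenyl]propanoate | CC(C)=CCC/C(C)=C/COc1ccc([C@H](OC(C)=O)CC(=O)OCC)cc1
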